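The readings were generated by integration with made-up constants; scatter was added.

The target climbs and then sinks in the dawn run, from 51.8% at 25.0 h to 45.3% at 40.0 h, but the question is how much electrophile has reacted, so I follow the electrophile.

the same everywhere: electrophile 0.050 M
- dawn: nucleophile 0.11 M; run made earlier
- autumn: nucleophile 0.19 M; run made earlier
- eta: nucleophile 0.0900 M; time 40 h
- alpha: nucleophile 0.120 M; time 40 h
- delta: nucleophile 0.150 M; time 40 h

| run | time / h | electrophile / % | target / % |
|---|---|---|---|
| dawn | 2.00 | 85.2 | 15.8 |
| dawn | 6.00 | 62.7 | 34.6 |
| dawn | 12.0 | 44.3 | 45.6 |
| dawn | 15.0 | 41.6 | 48.7 |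
| dawn | 25.0 | 28.7 | 51.8 |
| dawn | 30.0 | 24.1 | 49.1 |
| dawn | 40.0 | 19.0 | 45.3 |
| autumn | 6.00 | 44.8 | 50.2 |
| autumn | 12.0 | 24.5 | 63.6 |
| autumn | 15.0 | 18.7 | 65.9 |
| autumn | 25.0 | 7.8 | 60.3 |
| autumn | 30.0 | 6.3 | 57.7 |
| autumn | 40.0 | 1.6 | 50.7 |

(readings scatter by 1 percentage point)

- what was read earlier has a scatter of 1 percentage point, one standard deviation

* part of the electrophile that has reacted at the end, eta
* part of the electrophile that has reacted at the end, alpha
* part of the electrophile that has reacted at the end, delta
* what raising the concentration of nucleophile from its lowest to its highest value here does to the part of the electrophile that has reacted (changes below 5 percentage points count as none) (no change / it rises / it falls)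

I take the electrophile's loss rate as k times c_electrophile times c_nucleophile, so the two runs give two separate readings of one constant, and they ought to agree. If each electrophile spends one nucleophile, integrating gives 0.501 /M/h from dawn at 40.0 h and 0.649 /M/h from autumn at 25.0 h, and these part. So one of my assumptions cheats, and I suspect the count. If each electrophile spends two nucleophiles, the same readings give 0.819 /M/h and 0.839 /M/h, which agree, so I trust that count.

I carry their mean, 0.829 /M/h, as a reading: k, the fraction of the electrophile lost per hour per molar of free nucleophile. One over k times c_nucleophile is then the electrophile's momentary time constant, the pseudo-first-order one, and it stretches as the nucleophile is spent. Integrating to 40 h with the nucleophile falling by two per electrophile, I get 71.7% reacted in eta, 84.9% in alpha and 92.7% in delta.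

The forecast, reasoning that “two nucleophiles are consumed per electrophile”, says 72% (67% to 77%) for eta, 85% (81% to 89%) for alpha, 93% (90% to 96%) for delta, and for the trend: it rises.

The flasks give 71.8%, 85.0% and 92.8%, so the trend is: it rises, and going from eta to delta lifts the part reacted by 21 percentage points.

    target → over-reaction product (k = 0.0211 /h)
    electrophile + nucleophile → acid set free + target (k = 0.832 /M/h)
    nucleophile + acid set free ⇌ protonated nucleophile, settled at all times (K = 47100 /M)

In eta at 40.0 h, the protonated nucleophile stands at 0.0359 M, level with the electrophile reacted, 0.0359 M, and that is where the second nucleophile sits. With k, the electrophile's time constant in eta has grown from 13.4 h on the charge to 66.2 h on the free nucleophile left, 20.2% of its charge.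

For a neighbour flask, which is delta with 0.020 M of electrophile, k gives 98.1% reacted at 40 h. The flask gives 98.1%.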